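**Retrosynthetic overview**
1. Target ⇐ 4(18)-exo-methylene (Markovnikov Cl⁺/H₂O) ⇐ C4 ketone; the C1/C12 (S)-2-methylbutanoates and C6/C19 acetates come from two separately unveiled diols.
2. Butenolide: Nozaki–Hiyama–Kishi addition of 4-bromofuran-2(5H)-one to the C12 aldehyde (held as a 1,12-lactol), which sets C12.
3. C5 quaternary centre (C19) and trans ring fusion: Stork silicon-tethered 5-exo radical cyclisation from the 6α-OH onto a Δ5(10) alkene, then Tamao oxidation.
4. Key step: Diels–Alder of a ring-A 2-silyloxydiene (from (R)-4-hydroxycyclohexenone) with tiglic aldehyde builds ring B and sets C8/C9.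
5. Ring order: ring A (bought) → ring B ([4+2]) → butenolide attached intact last.

Assumption: (R)-4-hydroxycyclohex-2-en-1-one (the quinic-acid-derived building block) is purchased; clerodane numbering and α/β descriptors (H-10 = β) are used for the decalin intermediates.

---

**Step 1**
Reactants: 1, (R)-4-hydroxycyclohex-2-en-1-one
Product: 2, (R)-4-(tert-butyldimethylsilyloxy)cyclohex-2-en-1-one
Conditions: TBSCl, imidazole, DMF, 0 °C → rt
Reagents that add atoms: TBSCl, CC(C)(C)[Si](C)(C)Cl
Why: Standard silyl ether protection; the carbinol stereocentre (future C1) is untouched.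

**Step 2**
Reactants: 2
Product: 3, (R)-4-(TBSO)-2-iodocyclohex-2-en-1-one
Conditions: I₂, pyridine, CH₂Cl₂, 0 °C → rt
Reagents that add atoms: iodine, II
Why: Johnson α-iodination of an enone (pyridine conjugate addition, iodination, elimination) gives the vinyl iodide at the future C5.

**Step 3**
Reactants: 3
Product: 4, (8R)-8-(TBSO)-6-iodo-1,4-dioxaspiro[4.5]dec-6-ene
Conditions: (TMSOCH₂)₂, TMSOTf (cat.), CH₂Cl₂, −78 → −20 °C
Reagents that add atoms: 1,2-bis(trimethylsilyloxy)ethane, C[Si](C)(C)OCCO[Si](C)(C)C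
Why: Noyori ketalisation masks the ketone (future C4) under conditions that spare the TBS ether and allows halogen–metal exchange.

**Step 4**
Reactants: 4
Product: 5, 1-[(8R)-8-(TBSO)-1,4-dioxaspiro[4.5]dec-6-en-6-yl]ethan-1-one
Conditions: t-BuLi (2.1 equiv), THF, −78 °C; then MeCON(OMe)Me
Reagents that add atoms: N-methoxy-N-methylacetamide, CC(=O)N(C)OC
Why: Iodine–lithium exchange gives the α-ketal vinyllithium, and Weinreb acylation installs C6–C7 as a methyl ketone without over-addition.

**Step 5**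
Reactants: 5
Product: 6, 2-silyloxydiene (6-[1-(TBSO)vinyl]-8-(TBSO)-1,4-dioxaspiro[4.5]dec-6-ene, 8R)
Conditions: TBSOTf, Et₃N, CH₂Cl₂, −78 → 0 °C
Reagents that add atoms: TBSOTf, CC(C)(C)[Si](C)(C)OS(=O)(=O)C(F)(F)F
Why: Kinetic soft enolisation at the methyl group gives the cross-conjugated diene C10=C5–C6(OTBS)=C7.

**Step 6 (key step)**
Reactants: 6; 7, tiglic aldehyde [(E)-2-methylbut-2-enal]
Product: 8, Diels–Alder adduct: 4,4-ethylenedioxy-1β,6-bis(TBSO)-8α,9α-dimethyl-10βH-octal-5-ene-9β-carbaldehyde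
Conditions: Me₂AlCl (1.1 equiv, precomplexed with 7), CH₂Cl₂, −78 → −40 °C
Reagents that add atoms: none
Why: Lewis-acid Diels–Alder in which the siloxy-activated C7 terminus bonds to the enal β-carbon, the E-enal gives cis 8,9-dimethyls, the α-methyl enal reacts exo (CHO cis to H-10), and the dienophile adds to the face of C10 trans to the allylic C1-OTBS, setting C8, C9 and C10 from C1.

**Step 7**
Reactants: 8
Product: 9, 4,4-ethylenedioxy-1β-TBSO-8α,9α-dimethyl-6-oxo-octal-5(10)-ene-9β-carbaldehyde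
Conditions: Pd(OAc)₂ (1.1 equiv), MeCN, 40 °C
Reagents that add atoms: none
Why: Saegusa–Ito oxidation of the silyl enol ether is regiospecific because H-10 is the only β-hydrogen available to Pd at C5 (C4 is a ketal); C8/C9 are unaffected and C10 is reset in step 12.

**Step 8**
Reactants: 9
Product: 10, 9β-(2-methoxyvinyl) enone (E/Z mixture)
Conditions: MeOCH₂PPh₃Cl, KHMDS, THF, −78 → 0 °C
Reagents that add atoms: (methoxymethyl)triphenylphosphonium chloride, COC[P+](c1ccccc1)(c1ccccc1)c1ccccc1.[Cl-]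
Why: Wittig methoxymethylenation of the non-enolisable neopentyl aldehyde in preference to the hindered tetrasubstituted enone adds C12.

**Step 9**
Reactants: 10
Product: 11, 9β-[(1,3-dioxolan-2-yl)methyl] enone
Conditions: ethylene glycol, PPTS, CH₂Cl₂, rt
Reagents that add atoms: ethylene glycol, OCCO
Why: Acid-catalysed acetalisation of the enol ether makes C11 a saturated CH₂, so no π-system sits next to the later C10 radical (avoids a 1,2-vinyl shift).

**Step 10**
Reactants: 11
Product: 12, 6α-allylic alcohol (Δ5(10))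
Conditions: NaBH₄, CeCl₃·7H₂O, MeOH, −78 °C
Reagents that add atoms: none
Why: Luche 1,2-reduction with axial hydride delivery (as in carvone → cis-carveol) gives the pseudo-equatorial 6α-OH cis to the 8α-methyl.

**Step 11**
Reactants: 12
Product: 13, 6α-O-(bromomethyl)dimethylsilyl ether
Conditions: BrCH₂SiMe₂Cl, Et₃N, DMAP (cat.), CH₂Cl₂, 0 °C
Reagents that add atoms: (bromomethyl)chlorodimethylsilane, C[Si](C)(Cl)CBr
Why: Silylation of the only free hydroxyl installs the radical tether that carries the future C19.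

**Step 12**
Reactants: 13
Product: 14, cyclic siloxane (6α-O–SiMe₂–C19H₂–C5α), trans-decalin with 10β-H
Conditions: Bu₃SnH (syringe pump), AIBN (cat.), PhH, 80 °C, 0.01 M
Reagents that add atoms: none
Why: Stork–Nishiyama silicon-tethered 5-exo radical cyclisation delivers C19 to C5 on the α face (cis to the 6α-O), and the C10 radical takes hydrogen from the β face opposite the new ring and the axial 9α-methyl, setting C5 and the trans C10.

**Step 13**
Reactants: 14
Product: 15, 6α,19-diol
Conditions: 30% H₂O₂, KF, KHCO₃, THF–MeOH, 40 °C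
Reagents that add atoms: hydrogen peroxide, OO
Why: Tamao–Fleming oxidation converts C19–Si into C19–OH and releases the 6α-OH with no change at any stereocentre.

**Step 14**
Reactants: 15
Product: 16, 6α,19-diacetate
Conditions: Ac₂O, pyridine, DMAP (cat.), rt
Reagents that add atoms: acetic anhydride, CC(=O)OC(C)=O
Why: Acetylation of the only two free hydroxyls installs both target acetates while O1 is still silylated.

**Step 15**
Reactants: 16
Product: 17, 6α,19-diacetoxy-4-oxo-1β,12-lactol (anomeric mixture)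
Conditions: TFA–H₂O (9:1), CH₂Cl₂, 0 °C → rt
Reagents that add atoms: water, O
Why: Acid hydrolysis removes both dioxolanes and the TBS ether, and the freed 1β-OH closes on the C12 aldehyde as a six-membered lactol; the β-acetoxy ketone cannot eliminate because C5 is quaternary.

**Step 16**
Reactants: 17; 18, 4-bromofuran-2(5H)-one
Product: 19, 6α,19-diacetoxy-1β,12(S)-dihydroxy-4-oxo-butenolide diol
Conditions: CrCl₂ (8 equiv), NiCl₂ (2 mol %), 18 (3 equiv), DMF–THF, rt
Reagents that add atoms: none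
Why: Nozaki–Hiyama–Kishi coupling adds the alkenylchromium only to the aldehyde (open lactol form), not to the ketone or esters; with Cr bridging O1 and the aldehyde oxygen, attack from the exposed face away from C9 and axial H-8 is expected to give 12S.

**Step 17**
Reactants: 19; 20, (S)-2-methylbutanoic anhydride
Product: 21, 1β,12(S)-bis[(S)-2-methylbutanoyloxy]-6α,19-diacetoxy-4-ketone
Conditions: 20 (4 equiv), DMAP, pyridine, CH₂Cl₂, rt → 35 °C
Reagents that add atoms: none
Why: DMAP-catalysed acylation esterifies both secondary hydroxyls in one operation without epimerising the acyl α-stereocentre.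

**Step 18**
Reactants: 21
Product: 22, 4(18)-exo-methylene compound
Conditions: Zn, CH₂Br₂, TiCl₄ (preformed Lombardo reagent), THF–CH₂Cl₂, 0 °C → rt
Reagents that add atoms: dibromomethane, BrCBr
Why: Takai–Lombardo methylenation is non-basic and selective for the ketone over the four esters and the butenolide.

**Step 19**
Reactants: 22
Product: 23, ajugaciliatin A
Conditions: trichloroisocyanuric acid (0.4 equiv), acetone–H₂O (4:1), 0 °C
Reagents that add atoms: trichloroisocyanuric acid, O=C1N(Cl)C(=O)N(Cl)C(=O)N1Cl; water, O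
Why: Markovnikov chlorohydrin formation in which Cl⁺ adds to C18 from the less hindered β face (anti to axial C19) and water opens at tertiary C4 from the α face, giving 4α-OH/18-Cl; the electron-poor butenolide alkene is inert.

---

**Compound list**

1 | (R)-4-hydroxycyclohex-2-en-1-one | O=C1C=C[C@H](O)CC1 | starting material
2 | (R)-4-(TBSO)cyclohex-2-en-1-one | O=C1C=C[C@H](O[Si](C)(C)C(C)(C)C)CC1 | intermediate
3 | (R)-4-(TBSO)-2-iodocyclohex-2-en-1-one | O=C1C(I)=C[C@H](O[Si](C)(C)C(C)(C)C)CC1 | intermediate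
4 | (8R)-8-(TBSO)-6-iodo-1,4-dioxaspiro[4.5]dec-6-ene | IC1=C[C@H](O[Si](C)(C)C(C)(C)C)CCC12OCCO2 | intermediate
5 | 1-[(8R)-8-(TBSO)-1,4-dioxaspiro[4.5]dec-6-en-6-yl]ethanone | CC(=O)C1=C[C@H](O[Si](C)(C)C(C)(C)C)CCC12OCCO2 | intermediate
6 | ring-A 2-silyloxydiene | C=C(O[Si](C)(C)C(C)(C)C)C1=C[C@H](O[Si](C)(C)C(C)(C)C)CCC12OCCO2 | intermediate
7 | tiglic aldehyde, (E)-2-methylbut-2-enal | C/C=C(\C)C=O | starting material
8 | Diels–Alder adduct (1β,6-bis-TBSO, 4-ketal, 8α,9α-Me₂, 9β-CHO, 10β-H, Δ5) | O=C[C@@]1(C)[C@H](C)CC(O[Si](C)(C)C(C)(C)C)=C2[C@@H]1[C@H](O[Si](C)(C)C(C)(C)C)CCC23OCCO3 | intermediate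
9 | Δ5(10)-6-one 9β-carbaldehyde | O=C[C@@]1(C)[C@H](C)CC(=O)C2=C1[C@H](O[Si](C)(C)C(C)(C)C)CCC23OCCO3 | intermediate
10 | 9β-(2-methoxyvinyl) enone (E/Z) | COC=C[C@@]1(C)[C@H](C)CC(=O)C2=C1[C@H](O[Si](C)(C)C(C)(C)C)CCC23OCCO3 | intermediate
11 | 9β-(1,3-dioxolan-2-ylmethyl) enone | O1CCOC1C[C@@]2(C)[C@H](C)CC(=O)C3=C2[C@H](O[Si](C)(C)C(C)(C)C)CCC34OCCO4 | intermediate
12 | 6α-allylic alcohol | O1CCOC1C[C@@]2(C)[C@H](C)C[C@H](O)C3=C2[C@H](O[Si](C)(C)C(C)(C)C)CCC34OCCO4 | intermediate
13 | 6α-O-SiMe₂CH₂Br ether | O1CCOC1C[C@@]2(C)[C@H](C)C[C@H](O[Si](C)(C)CBr)C3=C2[C@H](O[Si](C)(C)C(C)(C)C)CCC34OCCO4 | intermediate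
14 | cyclised siloxane (5α-C19, 10β-H, trans-decalin) | O1CCOC1C[C@@]2(C)[C@H](C)C[C@@H]5O[Si](C)(C)C[C@]53[C@@H]2[C@H](O[Si](C)(C)C(C)(C)C)CCC34OCCO4 | intermediate
15 | 6α,19-diol | O1CCOC1C[C@@]2(C)[C@H](C)C[C@H](O)[C@]3(CO)[C@@H]2[C@H](O[Si](C)(C)C(C)(C)C)CCC34OCCO4 | intermediate
16 | 6α,19-diacetate | O1CCOC1C[C@@]2(C)[C@H](C)C[C@H](OC(C)=O)[C@]3(COC(C)=O)[C@@H]2[C@H](O[Si](C)(C)C(C)(C)C)CCC34OCCO4 | intermediate
17 | 4-keto 1β,12-lactol diacetate (anomers) | OC1C[C@@]2(C)[C@H](C)C[C@H](OC(C)=O)[C@]3(COC(C)=O)[C@@H]2[C@H](O1)CCC3=O | intermediate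
18 | 4-bromofuran-2(5H)-one | O=C1C=C(Br)CO1 | starting material
19 | 1β,12S-diol butenolide, 4-ketone, 6α,19-diacetate | O[C@@H](C[C@@]1(C)[C@H](C)C[C@H](OC(C)=O)[C@]2(COC(C)=O)[C@@H]1[C@H](O)CCC2=O)C1=CC(=O)OC1 | intermediate
20 | (S)-2-methylbutanoic anhydride | CC[C@H](C)C(=O)OC(=O)[C@@H](C)CC | starting material
21 | 1β,12S-bis[(S)-2-methylbutanoate] 4-ketone | CC[C@H](C)C(=O)O[C@@H](C[C@@]1(C)[C@H](C)C[C@H](OC(C)=O)[C@]2(COC(C)=O)[C@@H]1[C@H](OC(=O)[C@@H](C)CC)CCC2=O)C1=CC(=O)OC1 | intermediate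
22 | 4(18)-exo-methylene tetraester | CC[C@H](C)C(=O)O[C@@H](C[C@@]1(C)[C@H](C)C[C@H](OC(C)=O)[C@]2(COC(C)=O)[C@@H]1[C@H](OC(=O)[C@@H](C)CC)CCC2=C)C1=CC(=O)OC1 | intermediate
23 | ajugaciliatin A | CC[C@H](C)C(=O)O[C@@H](C[C@@]1(C)[C@H](C)C[C@H](OC(C)=O)[C@]2(COC(C)=O)[C@@H]1[C@H](OC(=O)[C@@H](C)CC)CC[C@]2(O)CCl)C1=CC(=O)OC1 | target

---

**Total step count:** 19
**Longest linear sequence:** 19 steps (from 1)

**Three steps most likely to fail**

- **Step 6 (Diels–Alder).** Risks: modest face or exo selectivity with the hindered trisubstituted enal, and Lewis-acid damage to the allylic ketal or silyl enol ether (Mukaiyama-type side reactions). Fallback: make it intramolecular. Start from (S)-1, esterify the C1 hydroxyl with tiglic acid so the dienophile is delivered on the face syn to O1, open the resulting γ-lactone by DIBAL/Wittig, and invert C1 at the end by Mitsunobu esterification with (S)-2-methylbutanoic acid.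
- **Step 16 (NHK coupling, C12).** Risks: 1,5-induction from the ring is the weakest stereocontrol in the route, and the lactol may react sluggishly. Fallback: change the nucleophile to 3-furyl-Ti(OiPr)₃ for a chelation-controlled addition to the hydroxy-aldehyde, esterify, then convert the furan to the butenolide by ¹O₂/i-Pr₂NEt followed by NaBH₄, done before the C4 ketal is removed.
- **Step 19 (chlorohydrin).** Risks: ene-type allylic chlorination, or water attacking C4 from the β face. Fallback: go through the epoxide instead. Treat 22 with NBS/aqueous DME to give the bromohydrin, close with K₂CO₃ to the 4α,18-epoxide, and open at C18 with LiCl/AcOH (or pyridinium chloride).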